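**Retrosynthetic overview**
1. Last bond: C5–C6 (with the C5 carbinol and the 6E alkene) by a light-driven cobalt-catalysed reductive coupling of alkyne 21 (ring B half) with β-acetoxy aldehyde 27 (ring A half).
2. 27: ring A is bought as the symmetrical pyranone 22; one ethyl group is joined to (S)-Roche aldehyde 4 by a lateral aldol (C2–C3), acetylated in the same flask.
3. 21: ring B is the only ring made (step 10), by C-acylation of bis-silyl dienol ether 17 with acid chloride 18 and cyclodehydration of triketone 19.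
4. 18 comes from (S)-Roche ester 1 (C8 centre); 17 from methyl (S)-3-hydroxypentanoate 9 (Fráter–Seebach methylation) and pentan-3-one 13.
5. Ring order: ring A purchased, ring B formed in step 10, no ring formed afterwards.

Assumption: the SMILES is read literally as the (2R,3R,4S,5S,6E,8R)-non-6-en-3-yl acetate with a (2S,3S)-3-hydroxypentan-2-yl side chain; 1, 9, 13 and 22 are taken as purchasable.

**Route**

Step 1
Reactants: 1 methyl (S)-3-hydroxy-2-methylpropanoate
Product: 2 methyl (S)-3-[(tert-butyldimethylsilyl)oxy]-2-methylpropanoate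
Conditions: TBSCl, imidazole, DMF, 0 °C to rt
Reagents that add atoms: tert-butyldimethylsilyl chloride CC(C)(C)[Si](C)(C)Cl
Why: Standard silyl ether formation on the primary alcohol; the bought stereocentre is not touched.

Step 2
Reactants: 2 methyl (S)-3-[(tert-butyldimethylsilyl)oxy]-2-methylpropanoate
Product: 4 (S)-3-[(tert-butyldimethylsilyl)oxy]-2-methylpropanal, via diisobutylaluminium hemiacetal of 2 3 (not isolated)
Conditions: DIBAL-H (1.05 equiv), CH2Cl2, −78 °C; MeOH, aq. Rochelle salt; used crude, divided between steps 3 and 12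
Reagents that add atoms: none
Why: Partial ester reduction with DIBAL-H: the tetrahedral aluminium hemiacetal 3 survives at −78 °C and releases the aldehyde only on work-up, and 4 is used cold and crude to keep the α-stereocentre.

Step 3
Reactants: 4 (S)-3-[(tert-butyldimethylsilyl)oxy]-2-methylpropanal
Product: 5 (R)-tert-butyl[(4,4-dibromo-2-methylbut-3-en-1-yl)oxy]dimethylsilane
Conditions: CBr4, PPh3, Zn, CH2Cl2, rt; then 4, 0 °C
Reagents that add atoms: carbon tetrabromide BrC(Br)(Br)Br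
Why: Corey–Fuchs (Ramirez) dibromo-olefination; the neutral Wittig-type conditions do not epimerise the α-methyl aldehyde.

Step 4
Reactants: 5 (R)-tert-butyl[(4,4-dibromo-2-methylbut-3-en-1-yl)oxy]dimethylsilane
Product: 7 (R)-tert-butyldimethyl[(2-methylpent-3-yn-1-yl)oxy]silane, via lithium (R)-4-[(tert-butyldimethylsilyl)oxy]-3-methylbut-1-yn-1-ide 6 (not isolated)
Conditions: n-BuLi (2.1 equiv), THF, −78 °C; MeI, −78 °C to rt
Reagents that add atoms: iodomethane CI
Why: Second stage of the Corey–Fuchs sequence (Br/Li exchange, rearrangement to acetylide 6, C-methylation); the propargylic stereocentre is not deprotonated at −78 °C.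

Step 5
Reactants: 7 (R)-tert-butyldimethyl[(2-methylpent-3-yn-1-yl)oxy]silane
Product: 8 (R)-2-methylpent-3-ynoic acid
Conditions: Jones reagent (CrO3, H2SO4, H2O), acetone, 0 °C, short reaction time
Reagents that add atoms: water O
Why: Jones oxidation cleaves the primary silyl ether and oxidises the alcohol through the aldehyde hydrate to the acid in one pot; cold, short, acidic conditions limit enolisation of the α-stereocentre.

Step 6
Reactants: 9 methyl (S)-3-hydroxypentanoate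
Product: 11 methyl (2S,3S)-3-hydroxy-2-methylpentanoate, via dilithium alkoxide–enolate of 9 10 (not isolated)
Conditions: LDA (2.2 equiv), THF, −78 to −20 °C; MeI, DMPU, −78 to 0 °C
Reagents that add atoms: iodomethane CI
Why: Fráter–Seebach alkylation: the chelated dianion 10 is methylated anti to the C3 ethyl-bearing centre, so the bought C3 sets C2 (2S, anti, typically ≥ 95:5).

Step 7
Reactants: 11 methyl (2S,3S)-3-hydroxy-2-methylpentanoate
Product: 12 methyl (2S,3S)-3-[(tert-butyldimethylsilyl)oxy]-2-methylpentanoate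
Conditions: TBSOTf, 2,6-lutidine, CH2Cl2, 0 °C
Reagents that add atoms: tert-butyldimethylsilyl trifluoromethanesulfonate CC(C)(C)[Si](C)(C)OS(=O)(=O)C(F)(F)F
Why: Standard silylation of a hindered secondary alcohol with the silyl triflate; no stereocentre is affected.

Step 8
Reactants: 12 methyl (2S,3S)-3-[(tert-butyldimethylsilyl)oxy]-2-methylpentanoate; 13 pentan-3-one
Product: 15 (6S,7S)-7-[(tert-butyldimethylsilyl)oxy]-4,6-dimethylnonane-3,5-dione (C4 epimers/enol), via lithium pent-2-en-3-olate 14 (not isolated)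
Conditions: 13 (3 equiv), LDA (3 equiv), THF, −78 °C; then 12, −78 to 0 °C; aqueous work-up
Reagents that add atoms: none
Why: Crossed Claisen condensation of the ketone enolate (in excess) with the ester, driven by deprotonation of the β-diketone at C4, which also shields the C6 stereocentre from enolisation.

Step 9
Reactants: 15 (6S,7S)-7-[(tert-butyldimethylsilyl)oxy]-4,6-dimethylnonane-3,5-dione
Product: 17 (6S,7S)-7-[(tert-butyldimethylsilyl)oxy]-4,6-dimethyl-3,5-bis[(trimethylsilyl)oxy]nona-2,4-diene (E/Z mixture), via dilithium dienediolate of 15 16 (not isolated)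
Conditions: LDA (2.2 equiv), THF, −78 to 0 °C; TMSCl, −78 °C to rt; filtered through pentane, used crude
Reagents that add atoms: chlorotrimethylsilane C[Si](C)(C)Cl
Why: β-Diketone dianion formation (central CH, then the less hindered ethyl CH2 under kinetic control) and double O-silylation give the 1,3-bis(silyl enol ether).

Step 10
Reactants: 8 (R)-2-methylpent-3-ynoic acid; 17 (6S,7S)-7-[(tert-butyldimethylsilyl)oxy]-4,6-dimethyl-3,5-bis[(trimethylsilyl)oxy]nona-2,4-diene
Product: 20 2-[(2S,3S)-3-[(tert-butyldimethylsilyl)oxy]pentan-2-yl]-3,5-dimethyl-6-[(R)-pent-3-yn-2-yl]-4H-pyran-4-one, via (R)-2-methylpent-3-ynoyl chloride 18 (not isolated), via (4R,10S,11S)-11-[(tert-butyldimethylsilyl)oxy]-4,6,8,10-tetramethyltridec-2-yne-5,7,9-trione 19 (not isolated)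
Conditions: 8, 1-chloro-N,N,2-trimethylprop-1-en-1-amine, CH2Cl2, 0 °C; then 17, CH2Cl2, −78 to 20 °C; MeOH; solvent exchange, PPh3, CCl4, THF, rt
Reagents that add atoms: none
Why: Base-free acid chloride formation, C-acylation of the 1,3-bis(silyl enol ether) at its terminal carbon (Mukaiyama-type acylation) and PPh3/CCl4 cyclodehydration of the 1,3,5-triketone close ring B (γ-pyranone); no base is present, so the propargylic α-centre of 18/19 is kept.

Step 11
Reactants: 20 2-[(2S,3S)-3-[(tert-butyldimethylsilyl)oxy]pentan-2-yl]-3,5-dimethyl-6-[(R)-pent-3-yn-2-yl]-4H-pyran-4-one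
Product: 21 2-[(2S,3S)-3-hydroxypentan-2-yl]-3,5-dimethyl-6-[(R)-pent-3-yn-2-yl]-4H-pyran-4-one
Conditions: HF·pyridine, THF, 0 °C to rt
Reagents that add atoms: none
Why: Mildly acidic fluoride desilylation; a basic fluoride source is avoided because the C–H between the pyranone and the alkyne is acidic.

Step 12
Reactants: 22 2,6-diethyl-3,5-dimethyl-4H-pyran-4-one; 4 (S)-3-[(tert-butyldimethylsilyl)oxy]-2-methylpropanal
Product: 25 (2R,3R,4S)-5-[(tert-butyldimethylsilyl)oxy]-2-(6-ethyl-3,5-dimethyl-4-oxo-4H-pyran-2-yl)-4-methylpentan-3-yl acetate, via lithium 2-ethyl-6-ethylidene-3,5-dimethyl-6H-pyran-4-olate 23 (not isolated), via lithium (2R,3R,4S)-5-[(tert-butyldimethylsilyl)oxy]-2-(6-ethyl-3,5-dimethyl-4-oxo-4H-pyran-2-yl)-4-methylpentan-3-olate 24 (not isolated)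
Conditions: 22 (1.1 equiv), LiHMDS (1.05 equiv), THF, −78 °C; 4 (1.0 equiv), −78 °C; Ac2O, −78 to 0 °C; chromatography
Reagents that add atoms: acetic anhydride CC(=O)OC(C)=O
Why: Lateral (vinylogous) aldol of the pyranone dienolate 23: the aldehyde is attacked on its Felkin–Anh face (non-chelating β-silyloxy group, 3,4-syn, giving 3R next to the bought 4S centre) and the ethylidene dienolate reacts through an open transition state to the 2,3-anti adduct (2R), the aldolate 24 being acetylated cold before retro-aldol can erode the ratio; minor diastereomers are removed by chromatography.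

Step 13
Reactants: 25 (2R,3R,4S)-5-[(tert-butyldimethylsilyl)oxy]-2-(6-ethyl-3,5-dimethyl-4-oxo-4H-pyran-2-yl)-4-methylpentan-3-yl acetate
Product: 26 (2R,3R,4S)-2-(6-ethyl-3,5-dimethyl-4-oxo-4H-pyran-2-yl)-5-hydroxy-4-methylpentan-3-yl acetate
Conditions: HF·pyridine, pyridine, THF, 0 °C
Reagents that add atoms: none
Why: Buffered acidic desilylation of the primary silyl ether; without base the secondary acetate does not migrate to the new primary alcohol.

Step 14
Reactants: 26 (2R,3R,4S)-2-(6-ethyl-3,5-dimethyl-4-oxo-4H-pyran-2-yl)-5-hydroxy-4-methylpentan-3-yl acetate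
Product: 27 (2R,3S,4R)-2-(6-ethyl-3,5-dimethyl-4-oxo-4H-pyran-2-yl)-4-methyl-5-oxopentan-3-yl acetate
Conditions: Dess–Martin periodinane, CH2Cl2, 0 °C to rt; filtered and used at once
Reagents that add atoms: none
Why: Dess–Martin oxidation is neutral to weakly acidic, so the β-acetoxy aldehyde neither eliminates nor epimerises (the CIP descriptors change only because the priorities change).

Step 15
Reactants: 21 2-[(2S,3S)-3-hydroxypentan-2-yl]-3,5-dimethyl-6-[(R)-pent-3-yn-2-yl]-4H-pyran-4-one; 27 (2R,3S,4R)-2-(6-ethyl-3,5-dimethyl-4-oxo-4H-pyran-2-yl)-4-methyl-5-oxopentan-3-yl acetate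
Product: 28 (2R,3R,4S,5S,6E,8R)-2-(6-ethyl-3,5-dimethyl-4-oxo-4H-pyran-2-yl)-5-hydroxy-8-{6-[(2S,3S)-3-hydroxypentan-2-yl]-3,5-dimethyl-4-oxo-4H-pyran-2-yl}-4,6-dimethylnon-6-en-3-yl acetate (target)
Conditions: 21 (1.0 equiv), 27 (1.3 equiv), CoBr2 (10 mol %), dppp (12 mol %), 4CzIPN (2 mol %), Hantzsch ester (1.5 equiv), degassed MeCN/THF, 450 nm LEDs, 10 °C; HPLC
Reagents that add atoms: none
Why: Proposed new method: a visible-light Co/photoredox reductive alkyne–aldehyde coupling used under substrate control to join two complete fragments; photoreduced Co(I)(dppp) binds 21 and 27 and undergoes oxidative cyclisation to an oxacobaltacyclopentene, forming C5–C6 at the methyl-bearing alkyne carbon (the branched pyranyl-bearing carbon stays on Co, away from the aldehyde substituent) on the Felkin–Anh face of 27 (bond formation anti to the acetoxy-bearing C3, giving the 4,5-syn, 5S carbinol), and protons from the oxidised Hantzsch ester then cleave Co–O and Co–C with retention so that H and C5 are cis across the new alkene (6E), the reduced photocatalyst returning Co(III) to Co(I); closest known reaction type: Ni(0)- and Co-catalysed reductive couplings of alkynes with aldehydes to allylic alcohols (including light-driven ones with aryl alkynes), not yet shown for an unsymmetrical dialkyl 2-alkyne with an α-stereogenic β-acyloxy aldehyde under substrate control.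

**Compound list**
1 | methyl (S)-3-hydroxy-2-methylpropanoate ((S)-Roche ester) | COC(=O)[C@@H](C)CO | starting material
2 | methyl (S)-3-[(tert-butyldimethylsilyl)oxy]-2-methylpropanoate | COC(=O)[C@@H](C)CO[Si](C)(C)C(C)(C)C | intermediate
3 | diisobutylaluminium hemiacetal of 2 | COC(O[Al](CC(C)C)CC(C)C)[C@@H](C)CO[Si](C)(C)C(C)(C)C | intermediate
4 | (S)-3-[(tert-butyldimethylsilyl)oxy]-2-methylpropanal | O=C[C@@H](C)CO[Si](C)(C)C(C)(C)C | intermediate
5 | (R)-tert-butyl[(4,4-dibromo-2-methylbut-3-en-1-yl)oxy]dimethylsilane | BrC(Br)=C[C@@H](C)CO[Si](C)(C)C(C)(C)C | intermediate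
6 | lithium (R)-4-[(tert-butyldimethylsilyl)oxy]-3-methylbut-1-yn-1-ide | [Li]C#C[C@@H](C)CO[Si](C)(C)C(C)(C)C | intermediate
7 | (R)-tert-butyldimethyl[(2-methylpent-3-yn-1-yl)oxy]silane | CC#C[C@@H](C)CO[Si](C)(C)C(C)(C)C | intermediate
8 | (R)-2-methylpent-3-ynoic acid | CC#C[C@@H](C)C(=O)O | intermediate
9 | methyl (S)-3-hydroxypentanoate | COC(=O)C[C@@H](O)CC | starting material
10 | dilithium alkoxide–enolate of 9 | COC(O[Li])=C[C@@H](O[Li])CC | intermediate
11 | methyl (2S,3S)-3-hydroxy-2-methylpentanoate | COC(=O)[C@@H](C)[C@@H](O)CC | intermediate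
12 | methyl (2S,3S)-3-[(tert-butyldimethylsilyl)oxy]-2-methylpentanoate | COC(=O)[C@@H](C)[C@@H](O[Si](C)(C)C(C)(C)C)CC | intermediate
13 | pentan-3-one | CCC(=O)CC | starting material
14 | lithium pent-2-en-3-olate | CC=C(O[Li])CC | intermediate
15 | (6S,7S)-7-[(tert-butyldimethylsilyl)oxy]-4,6-dimethylnonane-3,5-dione | CCC(=O)C(C)C(=O)[C@@H](C)[C@@H](O[Si](C)(C)C(C)(C)C)CC | intermediate
16 | dilithium dienediolate of 15 | CC=C(O[Li])C(C)=C(O[Li])[C@@H](C)[C@@H](O[Si](C)(C)C(C)(C)C)CC | intermediate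
17 | (6S,7S)-7-[(tert-butyldimethylsilyl)oxy]-4,6-dimethyl-3,5-bis[(trimethylsilyl)oxy]nona-2,4-diene | CC=C(O[Si](C)(C)C)C(C)=C(O[Si](C)(C)C)[C@@H](C)[C@@H](O[Si](C)(C)C(C)(C)C)CC | intermediate
18 | (R)-2-methylpent-3-ynoyl chloride | CC#C[C@@H](C)C(Cl)=O | intermediate
19 | (4R,10S,11S)-11-[(tert-butyldimethylsilyl)oxy]-4,6,8,10-tetramethyltridec-2-yne-5,7,9-trione | CC#C[C@@H](C)C(=O)C(C)C(=O)C(C)C(=O)[C@@H](C)[C@@H](O[Si](C)(C)C(C)(C)C)CC | intermediate
20 | 2-[(2S,3S)-3-[(tert-butyldimethylsilyl)oxy]pentan-2-yl]-3,5-dimethyl-6-[(R)-pent-3-yn-2-yl]-4H-pyran-4-one | CC#C[C@@H](C)c1oc([C@@H](C)[C@@H](O[Si](C)(C)C(C)(C)C)CC)c(C)c(=O)c1C | intermediate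
21 | 2-[(2S,3S)-3-hydroxypentan-2-yl]-3,5-dimethyl-6-[(R)-pent-3-yn-2-yl]-4H-pyran-4-one | CC#C[C@@H](C)c1oc([C@@H](C)[C@@H](O)CC)c(C)c(=O)c1C | intermediate
22 | 2,6-diethyl-3,5-dimethyl-4H-pyran-4-one | CCc1oc(CC)c(C)c(=O)c1C | starting material
23 | lithium 2-ethyl-6-ethylidene-3,5-dimethyl-6H-pyran-4-olate | CC=C1OC(CC)=C(C)C(O[Li])=C1C | intermediate
24 | lithium (2R,3R,4S)-5-[(tert-butyldimethylsilyl)oxy]-2-(6-ethyl-3,5-dimethyl-4-oxo-4H-pyran-2-yl)-4-methylpentan-3-olate | CCc1oc([C@H](C)[C@H](O[Li])[C@@H](C)CO[Si](C)(C)C(C)(C)C)c(C)c(=O)c1C | intermediate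
25 | (2R,3R,4S)-5-[(tert-butyldimethylsilyl)oxy]-2-(6-ethyl-3,5-dimethyl-4-oxo-4H-pyran-2-yl)-4-methylpentan-3-yl acetate | CCc1oc([C@H](C)[C@H](OC(C)=O)[C@@H](C)CO[Si](C)(C)C(C)(C)C)c(C)c(=O)c1C | intermediate
26 | (2R,3R,4S)-2-(6-ethyl-3,5-dimethyl-4-oxo-4H-pyran-2-yl)-5-hydroxy-4-methylpentan-3-yl acetate | CCc1oc([C@H](C)[C@H](OC(C)=O)[C@@H](C)CO)c(C)c(=O)c1C | intermediate
27 | (2R,3S,4R)-2-(6-ethyl-3,5-dimethyl-4-oxo-4H-pyran-2-yl)-4-methyl-5-oxopentan-3-yl acetate | CCc1oc([C@H](C)[C@H](OC(C)=O)[C@@H](C)C=O)c(C)c(=O)c1C | intermediate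
28 | (2R,3R,4S,5S,6E,8R)-2-(6-ethyl-3,5-dimethyl-4-oxo-4H-pyran-2-yl)-5-hydroxy-8-{6-[(2S,3S)-3-hydroxypentan-2-yl]-3,5-dimethyl-4-oxo-4H-pyran-2-yl}-4,6-dimethylnon-6-en-3-yl acetate | CCc1oc([C@H](C)[C@H](OC(C)=O)[C@@H](C)[C@H](O)/C(C)=C/[C@@H](C)c2oc([C@@H](C)[C@@H](O)CC)c(C)c(=O)c2C)c(C)c(=O)c1C | target

**Totals and risks**
Total step count: 15. Longest linear sequence: 8 (steps 1, 2, 3, 4, 5, 10, 11, 15).

Most likely to fail, first: step 15, the proposed new coupling. The risks are the site of C–C bond formation on the dialkyl alkyne, a modest Felkin ratio at C5, alkyne-to-allene isomerisation and simple reduction of 27. The fallback uses known chemistry, sets out from 21 and comes back at 28. Pd-catalysed hydrostannation (Bu3SnH, PdCl2(PPh3)2, THF, 0 °C; syn addition, tin on the less hindered methyl-bearing carbon) gives 2-[(2S,3S)-3-hydroxypentan-2-yl]-3,5-dimethyl-6-[(R,E)-4-(tributylstannyl)pent-3-en-2-yl]-4H-pyran-4-one F1. Iododestannylation (I2, CH2Cl2, 0 °C) gives 2-[(2S,3S)-3-hydroxypentan-2-yl]-6-[(R,E)-4-iodopent-3-en-2-yl]-3,5-dimethyl-4H-pyran-4-one F2. A classical Nozaki–Hiyama–Kishi coupling of F2 with 27 (CrCl2, NiCl2 cat., DMSO, rt) then gives 28 by Felkin addition of the alkenylchromium.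

Second: step 12, the lateral aldol. Four diastereomers are possible, and both the anti preference and the Felkin ratio may be modest. The fallback sets out from 4 and 13 and comes back at 25. A boron-mediated anti aldol ((c-Hex)2BCl, Et3N, Et2O, −78 °C; E-enolate, Felkin) gives (4R,5R,6S)-7-[(tert-butyldimethylsilyl)oxy]-5-hydroxy-4,6-dimethylheptan-3-one F3. TESOTf/2,6-lutidine gives (4R,5R,6S)-7-[(tert-butyldimethylsilyl)oxy]-4,6-dimethyl-5-[(triethylsilyl)oxy]heptan-3-one F4. LDA then N-propionylimidazole gives (6R,7R,8S)-9-[(tert-butyldimethylsilyl)oxy]-4,6,8-trimethyl-7-[(triethylsilyl)oxy]nonane-3,5-dione F5. LDA (2 equiv) then N-propionylimidazole gives (8R,9R,10S)-11-[(tert-butyldimethylsilyl)oxy]-4,6,8,10-tetramethyl-9-[(triethylsilyl)oxy]undecane-3,5,7-trione F6. PPh3/CCl4 closes ring A to 2-[(2R,3R,4S)-5-[(tert-butyldimethylsilyl)oxy]-4-methyl-3-[(triethylsilyl)oxy]pentan-2-yl]-6-ethyl-3,5-dimethyl-4H-pyran-4-one F7. PPTS/MeOH removes the triethylsilyl group to give 2-[(2R,3R,4S)-5-[(tert-butyldimethylsilyl)oxy]-3-hydroxy-4-methylpentan-2-yl]-6-ethyl-3,5-dimethyl-4H-pyran-4-one F8, and Ac2O/DMAP/pyridine gives 25.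

Third: step 10, the acylation and ring closure. The C-acylation is hindered, and the propargylic α-centre of 18/19 may partly epimerise before ring closure. The fallback sets out from 7 and 15 and comes back at 19, which is cyclised to 20 as in step 10. TBAF (THF, 0 °C) gives (R)-2-methylpent-3-yn-1-ol F9, and Dess–Martin oxidation gives (R)-2-methylpent-3-ynal F10, used at once. Aldol addition of the dianion 16 (from 15, LDA, −78 °C) to F10 gives (4R,10S,11S)-11-[(tert-butyldimethylsilyl)oxy]-5-hydroxy-4,6,8,10-tetramethyltridec-2-yne-7,9-dione F11 as a diastereomer mixture, and Dess–Martin oxidation of F11 gives 19.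

**Further compounds**
F1 | step 15 | 2-[(2S,3S)-3-hydroxypentan-2-yl]-3,5-dimethyl-6-[(R,E)-4-(tributylstannyl)pent-3-en-2-yl]-4H-pyran-4-one | CCCC[Sn](CCCC)(CCCC)/C(C)=C/[C@@H](C)c1oc([C@@H](C)[C@@H](O)CC)c(C)c(=O)c1C
F2 | step 15 | 2-[(2S,3S)-3-hydroxypentan-2-yl]-6-[(R,E)-4-iodopent-3-en-2-yl]-3,5-dimethyl-4H-pyran-4-one | I/C(C)=C/[C@@H](C)c1oc([C@@H](C)[C@@H](O)CC)c(C)c(=O)c1C
F3 | step 12 | (4R,5R,6S)-7-[(tert-butyldimethylsilyl)oxy]-5-hydroxy-4,6-dimethylheptan-3-one | CCC(=O)[C@H](C)[C@H](O)[C@@H](C)CO[Si](C)(C)C(C)(C)C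
F4 | step 12 | (4R,5R,6S)-7-[(tert-butyldimethylsilyl)oxy]-4,6-dimethyl-5-[(triethylsilyl)oxy]heptan-3-one | CCC(=O)[C@H](C)[C@H](O[Si](CC)(CC)CC)[C@@H](C)CO[Si](C)(C)C(C)(C)C
F5 | step 12 | (6R,7R,8S)-9-[(tert-butyldimethylsilyl)oxy]-4,6,8-trimethyl-7-[(triethylsilyl)oxy]nonane-3,5-dione | CCC(=O)C(C)C(=O)[C@H](C)[C@H](O[Si](CC)(CC)CC)[C@@H](C)CO[Si](C)(C)C(C)(C)C
F6 | step 12 | (8R,9R,10S)-11-[(tert-butyldimethylsilyl)oxy]-4,6,8,10-tetramethyl-9-[(triethylsilyl)oxy]undecane-3,5,7-trione | CCC(=O)C(C)C(=O)C(C)C(=O)[C@H](C)[C@H](O[Si](CC)(CC)CC)[C@@H](C)CO[Si](C)(C)C(C)(C)C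
F7 | step 12 | 2-[(2R,3R,4S)-5-[(tert-butyldimethylsilyl)oxy]-4-methyl-3-[(triethylsilyl)oxy]pentan-2-yl]-6-ethyl-3,5-dimethyl-4H-pyran-4-one | CCc1oc([C@H](C)[C@H](O[Si](CC)(CC)CC)[C@@H](C)CO[Si](C)(C)C(C)(C)C)c(C)c(=O)c1C
F8 | step 12 | 2-[(2R,3R,4S)-5-[(tert-butyldimethylsilyl)oxy]-3-hydroxy-4-methylpentan-2-yl]-6-ethyl-3,5-dimethyl-4H-pyran-4-one | CCc1oc([C@H](C)[C@H](O)[C@@H](C)CO[Si](C)(C)C(C)(C)C)c(C)c(=O)c1C
F9 | step 10 | (R)-2-methylpent-3-yn-1-ol | CC#C[C@@H](C)CO
F10 | step 10 | (R)-2-methylpent-3-ynal | CC#C[C@@H](C)C=O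
F11 | step 10 | (4R,10S,11S)-11-[(tert-butyldimethylsilyl)oxy]-5-hydroxy-4,6,8,10-tetramethyltridec-2-yne-7,9-dione | CC#C[C@@H](C)C(O)C(C)C(=O)C(C)C(=O)[C@@H](C)[C@@H](O[Si](C)(C)C(C)(C)C)CC
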